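**Retrosynthetic overview**
1. The last operations are hydrogenolysis of nineteen benzyl ethers, one double galloylation, and Friedel–Crafts formation of the C4(middle)–C8(bottom) bond from a middle-unit flavan-4-ol.
2. Key disconnection: the pyran ring (ring C) of the middle unit is opened at O1–C8a and at C4a–C4. This gives an aryne on ring A of the middle unit (triple bond C4a≡C8a, top unit already on the future C6) and a three-carbon aldol fragment O1–C2–C3–C4(=O).
3. Enabling feature: C4a and C8a are adjacent carbons of benzene ring A that carry C4 and O1, the ortho pattern of an aryne. The oxygen on C5, next to C4a, steers the alkoxide to C8a and places the carbanion on C4a. Because the O1–C2 bond is never broken, a syn aldol maps with retention onto the 2,3-cis (epicatechin) array.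
4. The aryne precursor comes from the C4 cation of protected epicatechin and a 2-bromo-3,5-dibenzyloxyphenyl silyl ether, joined at the carbon between the two benzyloxy groups, so the 4→6 linkage is fixed before the middle ring exists. Retro-Brook shift and triflation follow. The aldehyde comes from an Evans syn glycolate aldol.
5. Ring order: the pyran rings of the top and bottom units come from (−)-epicatechin and (+)-catechin; the only ring built is the middle pyran ring (step 14).

Key step: step 14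

Remark on the chemistry: compounds 5, 13, 17 and 31 are taken as purchased, and flavan-4-ol 24 is carried as a mixture of C4 epimers because C4 is ionized in step 17.

**Step 1**
Reactants: 1 (−)-epicatechin
Product: 2 5,7,3',4'-tetra-O-benzyl-(−)-epicatechin
Conditions: BnBr (4.4 equiv), K2CO3, DMF, 0 °C → rt
Reagents that add atoms: benzyl bromide, BrCc1ccccc1
Why: Williamson etherification of the four phenols, which are far more acidic than the secondary alcohol, should leave the 3-hydroxyl free and C2 and C3 untouched.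

**Step 2**
Reactants: 2 5,7,3',4'-tetra-O-benzyl-(−)-epicatechin
Product: 3 4β-(2-ethoxyethoxy)-5,7,3',4'-tetra-O-benzyl-(−)-epicatechin
Conditions: DDQ (2 equiv), 2-ethoxyethanol (5 equiv), CH2Cl2, rt
Reagents that add atoms: 2-ethoxyethanol, CCOCCO
Why: DDQ benzylic oxidation at C4 gives a cation stabilized by ring A, which the alcohol should capture trans to the 3-hydroxyl (4β).

**Step 3**
Reactants: 3 4β-(2-ethoxyethoxy)-5,7,3',4'-tetra-O-benzyl-(−)-epicatechin
Product: 4 3-O-allyl-4β-(2-ethoxyethoxy)-5,7,3',4'-tetra-O-benzyl-(−)-epicatechin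
Conditions: NaH, allyl bromide, DMF, 0 °C → rt
Reagents that add atoms: allyl bromide, C=CCBr
Why: Williamson etherification of the secondary alkoxide installs an ether that survives n-BuLi and fluoride and touches no stereocentre.

**Step 4**
Reactants: 5 3,5-bis(benzyloxy)phenol
Product: 6 2-bromo-3,5-bis(benzyloxy)phenol
Conditions: NBS (1.0 equiv), i-Pr2NH (0.1 equiv), CH2Cl2, −78 → 0 °C
Reagents that add atoms: N-bromosuccinimide, O=C1CCC(=O)N1Br
Why: Amine-mediated ortho-selective electrophilic bromination of a phenol should deliver bromine next to the hydroxyl through the hydrogen-bonded N-bromoamine, the two ortho positions being equivalent.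

**Step 5**
Reactants: 6 2-bromo-3,5-bis(benzyloxy)phenol
Product: 7 [2-bromo-3,5-bis(benzyloxy)phenoxy]triisopropylsilane
Conditions: i-Pr3SiCl, imidazole, DMF, rt
Reagents that add atoms: chlorotriisopropylsilane, CC(C)[Si](Cl)(C(C)C)C(C)C
Why: Silylation of the phenol gives a bulky silyl ether that keeps the ring electron-rich and shields the one open position next to this oxygen.

**Step 6**
Reactants: 4 3-O-allyl-4β-(2-ethoxyethoxy)-5,7,3',4'-tetra-O-benzyl-(−)-epicatechin; 7 [2-bromo-3,5-bis(benzyloxy)phenoxy]triisopropylsilane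
Product: 8 top-unit 4β-aryl adduct (aryl = 2,6-bis(benzyloxy)-3-bromo-4-(triisopropylsilyloxy)phenyl)
Conditions: 7 (3 equiv), Me3SiOTf (0.2 equiv), 4 Å sieves, CH2Cl2, −78 → −40 °C; Et3N quench
Reagents that add atoms: none
Why: In this Lewis-acid Friedel–Crafts alkylation (the standard interflavan coupling) the flavan-4-yl cation should be attacked by the arene carbon between the two benzyloxy groups, anti to the C3 allyloxy group and the C2 aryl group, which sets the 4β configuration.

**Step 7**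
Reactants: 8 top-unit 4β-aryl adduct
Product: 9 2-bromophenol of the top-unit adduct
Conditions: Bu4NF (1.05 equiv), THF, 0 °C; aq NH4Cl
Reagents that add atoms: none
Why: Fluoride cleavage of an aryl silyl ether is much faster than any reaction of the benzyl or allyl ethers present.

**Step 8**
Reactants: 9 2-bromophenol of the top-unit adduct
Product: 12 silyl triflate (aryne precursor), via aryl trimethylsilyl ether 10 (not isolated), via lithium 2-(trimethylsilyl)phenoxide 11 (not isolated)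
Conditions: (Me3Si)2NH, THF, 65 °C, then evaporate; n-BuLi (1.1 equiv), THF, −78 °C; Tf2O (1.2 equiv), −78 → 0 °C
Reagents that add atoms: hexamethyldisilazane, C[Si](C)(C)N[Si](C)(C)C; trifluoromethanesulfonic anhydride, O=S(=O)(OS(=O)(=O)C(F)(F)F)C(F)(F)F
Why: O-silylation, bromine–lithium exchange with 1,3-retro-Brook shift of silicon from oxygen to carbon, and triflation of the phenoxide is the standard route to Kobayashi aryne precursors, and the exchange is faster than any reaction of the ethers.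

**Step 9**
Reactants: 13 2-(allyloxy)acetic acid; 14 (S)-4-benzyl-1,3-oxazolidin-2-one
Product: 16 (S)-3-[2-(allyloxy)acetyl]-4-benzyl-1,3-oxazolidin-2-one, via mixed pivalic anhydride 15 (not isolated)
Conditions: t-BuCOCl, Et3N, THF, −20 °C; then LiCl, 14, −20 °C → rt
Reagents that add atoms: none
Why: N-acylation of the oxazolidinone through the mixed anhydride (LiCl/Et3N variant) should take place at the less hindered glycolyl carbonyl.

**Step 10**
Reactants: 16 (S)-3-[2-(allyloxy)acetyl]-4-benzyl-1,3-oxazolidin-2-one; 17 3,4-bis(benzyloxy)benzaldehyde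
Product: 19 syn aldol adduct (2'S,3'R), via Z-dibutylboron enolate 18 (not isolated)
Conditions: Bu2BOTf, i-Pr2NEt, CH2Cl2, −78 → 0 °C; 17, −78 → 0 °C; pH 7 buffer, MeOH, H2O2, 0 °C
Reagents that add atoms: none
Why: In this Evans syn aldol the Z-boron enolate should react through a closed chair transition state on the face away from the benzyl group of the auxiliary, setting the future C2 (R) and C3 (R) of the middle unit in the syn relationship.

**Step 11**
Reactants: 19 syn aldol adduct (2'S,3'R)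
Product: 20 (2S,3R)-2-(allyloxy)-3-[3,4-bis(benzyloxy)phenyl]-3-hydroxy-N-methoxy-N-methylpropanamide
Conditions: MeNH(OMe)·HCl, AlMe3, CH2Cl2, −20 → 0 °C; aq HCl work-up
Reagents that add atoms: N,O-dimethylhydroxylamine hydrochloride, CNOC.Cl
Why: Weinreb transamination of the imide by the aluminium amide is assisted by the free β-hydroxyl and releases the auxiliary without touching the two stereocentres.

**Step 12**
Reactants: 20 hydroxy Weinreb amide
Product: 21 (2S,3R)-2-(allyloxy)-3-[3,4-bis(benzyloxy)phenyl]-N-methoxy-N-methyl-3-(triethylsilyloxy)propanamide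
Conditions: Et3SiCl, imidazole, DMF, 0 °C → rt
Reagents that add atoms: chlorotriethylsilane, CC[Si](Cl)(CC)CC
Why: Silylation of the secondary alcohol masks the future O1 as an ether that fluoride removes in the key step.

**Step 13**
Reactants: 21 silyloxy Weinreb amide
Product: 22 (2S,3R)-2-(allyloxy)-3-[3,4-bis(benzyloxy)phenyl]-3-(triethylsilyloxy)propanal
Conditions: i-Bu2AlH, THF, −78 °C; aq potassium sodium tartrate
Reagents that add atoms: none
Why: Reduction of a Weinreb amide stops at the aldehyde through the chelated tetrahedral intermediate, and the cold neutral work-up should keep the α-stereocentre.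

**Step 14**
Reactants: 12 silyl triflate (aryne precursor); 22 silyloxy aldehyde
Product: 24 middle-unit flavan-4-ol (C4 epimers), via aryne 23 (not isolated)
Conditions: 22 (1.5 equiv), CsF (4 equiv, added last), 18-crown-6 (4 equiv), THF, −20 °C → rt; aq NH4Cl
Reagents that add atoms: none
Why: Proposed new method: fluoride removes the trimethylsilyl group of 12 (triflate then leaves, giving aryne 23 with the triple bond between the future C4a and C8a) and the triethylsilyl group of 22 (giving the cesium alkoxide of the future O1) in the same flask with no O–H present, the alkoxide adds to the aryne and the aryl anion so formed adds to the tethered aldehyde, so that the O1–C8a bond and the C4a–C4 bond are made in one operation. The closest known reaction type is the aryne annulation of salicylaldehydes and salicylates (phenoxide addition to the aryne, then attack of the aryl anion on the ortho carbonyl group, giving xanthenols and xanthones), extended here to an aliphatic aldolate. The pyran ring closes by 6-exo-trig addition of the C4a anion to the C=O group. C2 and C3 are not made here but carried in from the aldol with the O1–C2 bond intact, so the syn aldol should appear with retention as the 2,3-cis (epicatechin) array, and the new C4 carbinol centre is left uncontrolled because step 17 ionizes it. The step needs regioselective addition of oxygen to the future C8a, which the benzyloxy group on the carbon next to the future C4a secures (inductive stabilization of the developing anion, as in 3-alkoxybenzynes), and it needs the aldolate to survive until capture without retro-aldol cleavage or enolization, which the simultaneous release of both partners, the absence of a proton source and the low temperature are meant to secure.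

**Step 15**
Reactants: 25 (+)-catechin
Product: 26 5,7,3',4'-tetra-O-benzyl-(+)-catechin
Conditions: BnBr (4.4 equiv), K2CO3, DMF, 0 °C → rt
Reagents that add atoms: benzyl bromide, BrCc1ccccc1
Why: Williamson etherification of the four phenols should leave the 3-hydroxyl free and the stereocentres untouched.

**Step 16**
Reactants: 26 5,7,3',4'-tetra-O-benzyl-(+)-catechin
Product: 27 3,5,7,3',4'-penta-O-benzyl-(+)-catechin
Conditions: NaH, BnBr, DMF, 0 °C → rt
Reagents that add atoms: benzyl bromide, BrCc1ccccc1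
Why: Williamson etherification of the 3-hydroxyl marks the bottom-unit oxygen that must stay free of gallate and is released only in the final hydrogenolysis.

**Step 17**
Reactants: 24 middle-unit flavan-4-ol (C4 epimers); 27 3,5,7,3',4'-penta-O-benzyl-(+)-catechin
Product: 28 protected trimer bis(allyl ether)
Conditions: 27 (4 equiv), Me3SiOTf (0.2 equiv), 4 Å sieves, CH2Cl2, −78 → −30 °C; Et3N quench
Reagents that add atoms: none
Why: In this acid-catalysed dehydrative Friedel–Crafts alkylation (interflavan coupling) ionization of the 4-hydroxyl gives the C4 cation of the middle unit, which C8 of 27 (the more nucleophilic position of a 5,7-dialkoxyflavan) should attack anti to the C3 allyloxy group to give the 4β (3,4-trans) linkage.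

**Step 18**
Reactants: 28 protected trimer bis(allyl ether)
Product: 30 trimer diol, via bis(prop-1-enyl) ether 29 (not isolated)
Conditions: [Ir(cod)(PMePh2)2]PF6 (10 mol %, activated by H2), THF, rt; then 1 M aq HCl, acetone, rt
Reagents that add atoms: none
Why: Iridium-catalysed isomerization of both allyl ethers to prop-1-enyl ethers followed by mild acidic hydrolysis of these enol ethers should free the top and middle 3-hydroxyls while benzyl ethers and interflavan bonds stay intact.

**Step 19**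
Reactants: 30 trimer diol; 31 3,4,5-tris(benzyloxy)benzoic acid
Product: 32 fully benzylated digallate
Conditions: 31 (6 equiv), DCC, DMAP, CH2Cl2, rt
Reagents that add atoms: none
Why: Steglich esterification should acylate the only two free hydroxyls (top and middle 3-OH) in one operation.

**Step 20**
Reactants: 32 fully benzylated digallate
Product: 33 target
Conditions: H2 (1 atm), Pd(OH)2 on carbon, THF/MeOH/H2O, rt
Reagents that add atoms: none
Why: Catalytic hydrogenolysis should remove all nineteen benzyl ethers while the gallate esters, the interflavan bonds and all stereocentres are unaffected.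

**Compound list**
1 | (−)-epicatechin, (2R,3R) | O[C@@H]1Cc2c(O)cc(O)cc2O[C@@H]1c1ccc(O)c(O)c1 | starting material
2 | 5,7,3',4'-tetra-O-benzyl-(−)-epicatechin, (2R,3R) | O[C@@H]1Cc2c(OCc5ccccc5)cc(OCc5ccccc5)cc2O[C@@H]1c1ccc(OCc5ccccc5)c(OCc5ccccc5)c1 | intermediate
3 | 4β-(2-ethoxyethoxy)-5,7,3',4'-tetra-O-benzyl-(−)-epicatechin, (2R,3R,4S) | O[C@@H]1[C@@H](OCCOCC)c2c(OCc5ccccc5)cc(OCc5ccccc5)cc2O[C@@H]1c1ccc(OCc5ccccc5)c(OCc5ccccc5)c1 | intermediate
4 | 3-O-allyl-4β-(2-ethoxyethoxy)-5,7,3',4'-tetra-O-benzyl-(−)-epicatechin, (2R,3R,4S) | C=CCO[C@@H]1[C@@H](OCCOCC)c2c(OCc5ccccc5)cc(OCc5ccccc5)cc2O[C@@H]1c1ccc(OCc5ccccc5)c(OCc5ccccc5)c1 | intermediate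
5 | 3,5-bis(benzyloxy)phenol | Oc1cc(OCc5ccccc5)cc(OCc5ccccc5)c1 | starting material
6 | 2-bromo-3,5-bis(benzyloxy)phenol | Oc1cc(OCc5ccccc5)cc(OCc5ccccc5)c1Br | intermediate
7 | [2-bromo-3,5-bis(benzyloxy)phenoxy]triisopropylsilane | CC(C)[Si](C(C)C)(C(C)C)Oc1cc(OCc5ccccc5)cc(OCc5ccccc5)c1Br | intermediate
8 | 3-O-allyl-5,7,3',4'-tetra-O-benzyl-(−)-epicatechin carrying at C4 (4β, trans to the 3-oxygen) a 2,6-bis(benzyloxy)-3-bromo-4-(triisopropylsilyloxy)phenyl group | C=CCO[C@@H]1[C@@H](c2c(OCc5ccccc5)cc(O[Si](C(C)C)(C(C)C)C(C)C)c(Br)c2OCc5ccccc5)c2c(OCc5ccccc5)cc(OCc5ccccc5)cc2O[C@@H]1c1ccc(OCc5ccccc5)c(OCc5ccccc5)c1 | intermediate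
9 | as 8 with free phenol: 2-bromo-3,5-bis(benzyloxy)-4-(flavan-4β-yl)phenol | C=CCO[C@@H]1[C@@H](c2c(OCc5ccccc5)cc(O)c(Br)c2OCc5ccccc5)c2c(OCc5ccccc5)cc(OCc5ccccc5)cc2O[C@@H]1c1ccc(OCc5ccccc5)c(OCc5ccccc5)c1 | intermediate
10 | trimethylsilyl ether of 9 | C=CCO[C@@H]1[C@@H](c2c(OCc5ccccc5)cc(O[Si](C)(C)C)c(Br)c2OCc5ccccc5)c2c(OCc5ccccc5)cc(OCc5ccccc5)cc2O[C@@H]1c1ccc(OCc5ccccc5)c(OCc5ccccc5)c1 | intermediate
11 | lithium 3,5-bis(benzyloxy)-4-(flavan-4β-yl)-2-(trimethylsilyl)phenoxide | [Li+].C=CCO[C@@H]1[C@@H](c2c(OCc5ccccc5)cc([O-])c([Si](C)(C)C)c2OCc5ccccc5)c2c(OCc5ccccc5)cc(OCc5ccccc5)cc2O[C@@H]1c1ccc(OCc5ccccc5)c(OCc5ccccc5)c1 | intermediate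
12 | 3,5-bis(benzyloxy)-4-(flavan-4β-yl)-2-(trimethylsilyl)phenyl trifluoromethanesulfonate (flavan = 3-O-allyl-5,7,3',4'-tetra-O-benzyl-(−)-epicatechin) | C=CCO[C@@H]1[C@@H](c2c(OCc5ccccc5)cc(OS(=O)(=O)C(F)(F)F)c([Si](C)(C)C)c2OCc5ccccc5)c2c(OCc5ccccc5)cc(OCc5ccccc5)cc2O[C@@H]1c1ccc(OCc5ccccc5)c(OCc5ccccc5)c1 | intermediate
13 | 2-(allyloxy)acetic acid | C=CCOCC(=O)O | starting material
14 | (S)-4-benzyl-1,3-oxazolidin-2-one | O=C1N[C@@H](Cc2ccccc2)CO1 | starting material
15 | 2-(allyloxy)acetic pivalic anhydride | C=CCOCC(=O)OC(=O)C(C)(C)C | intermediate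
16 | (S)-3-[2-(allyloxy)acetyl]-4-benzyl-1,3-oxazolidin-2-one | C=CCOCC(=O)N1[C@@H](Cc2ccccc2)COC1=O | intermediate
17 | 3,4-bis(benzyloxy)benzaldehyde | O=Cc1ccc(OCc5ccccc5)c(OCc5ccccc5)c1 | starting material
18 | Z-dibutylboron enolate of 16 | C=CCO/C=C(\OB(CCCC)CCCC)N1[C@@H](Cc2ccccc2)COC1=O | intermediate
19 | (4S)-3-[(2S,3R)-2-(allyloxy)-3-[3,4-bis(benzyloxy)phenyl]-3-hydroxypropanoyl]-4-benzyl-1,3-oxazolidin-2-one | C=CCO[C@H](C(=O)N1[C@@H](Cc2ccccc2)COC1=O)[C@H](O)c1ccc(OCc5ccccc5)c(OCc5ccccc5)c1 | intermediate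
20 | (2S,3R)-2-(allyloxy)-3-[3,4-bis(benzyloxy)phenyl]-3-hydroxy-N-methoxy-N-methylpropanamide | C=CCO[C@H](C(=O)N(C)OC)[C@H](O)c1ccc(OCc5ccccc5)c(OCc5ccccc5)c1 | intermediate
21 | (2S,3R)-2-(allyloxy)-3-[3,4-bis(benzyloxy)phenyl]-N-methoxy-N-methyl-3-(triethylsilyloxy)propanamide | C=CCO[C@H](C(=O)N(C)OC)[C@H](O[Si](CC)(CC)CC)c1ccc(OCc5ccccc5)c(OCc5ccccc5)c1 | intermediate
22 | (2S,3R)-2-(allyloxy)-3-[3,4-bis(benzyloxy)phenyl]-3-(triethylsilyloxy)propanal | C=CCO[C@H](C=O)[C@H](O[Si](CC)(CC)CC)c1ccc(OCc5ccccc5)c(OCc5ccccc5)c1 | intermediate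
23 | aryne from 12: 3,5-bis(benzyloxy)-4-(flavan-4β-yl)benzyne, triple bond between the former C–Si and C–OTf carbons | C=CCO[C@@H]1[C@@H](C2=C(OCc5ccccc5)C#CC=C2OCc5ccccc5)c2c(OCc5ccccc5)cc(OCc5ccccc5)cc2O[C@@H]1c1ccc(OCc5ccccc5)c(OCc5ccccc5)c1 | intermediate
24 | 3-O-allyl-tetra-O-benzyl-(−)-epicatechin-(4β→6)-[3-O-allyl-5,7,3',4'-tetra-O-benzyl-4-hydroxyflavan, (2R,3R), C4 epimers] | C=CCO[C@@H]1[C@@H](c2c(OCc5ccccc5)cc3c(c2OCc5ccccc5)C(O)[C@@H](OCC=C)[C@@H](c2ccc(OCc5ccccc5)c(OCc5ccccc5)c2)O3)c2c(OCc5ccccc5)cc(OCc5ccccc5)cc2O[C@@H]1c1ccc(OCc5ccccc5)c(OCc5ccccc5)c1 | intermediate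
25 | (+)-catechin, (2R,3S) | O[C@H]1Cc2c(O)cc(O)cc2O[C@@H]1c1ccc(O)c(O)c1 | starting material
26 | 5,7,3',4'-tetra-O-benzyl-(+)-catechin, (2R,3S) | O[C@H]1Cc2c(OCc5ccccc5)cc(OCc5ccccc5)cc2O[C@@H]1c1ccc(OCc5ccccc5)c(OCc5ccccc5)c1 | intermediate
27 | 3,5,7,3',4'-penta-O-benzyl-(+)-catechin, (2R,3S) | C(c5ccccc5)O[C@H]1Cc2c(OCc5ccccc5)cc(OCc5ccccc5)cc2O[C@@H]1c1ccc(OCc5ccccc5)c(OCc5ccccc5)c1 | intermediate
28 | protected trimer bis(allyl ether) | C=CCO[C@@H]1[C@@H](c2c(OCc5ccccc5)cc3c(c2OCc5ccccc5)[C@H](c2c(OCc5ccccc5)cc(OCc5ccccc5)c4c2O[C@H](c2ccc(OCc5ccccc5)c(OCc5ccccc5)c2)[C@@H](OCc5ccccc5)C4)[C@@H](OCC=C)[C@@H](c2ccc(OCc5ccccc5)c(OCc5ccccc5)c2)O3)c2c(OCc5ccccc5)cc(OCc5ccccc5)cc2O[C@@H]1c1ccc(OCc5ccccc5)c(OCc5ccccc5)c1 | intermediate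
29 | as 28 with both allyl ethers isomerized to (E)-prop-1-enyl ethers | C/C=C/O[C@@H]1[C@@H](c2c(OCc5ccccc5)cc3c(c2OCc5ccccc5)[C@H](c2c(OCc5ccccc5)cc(OCc5ccccc5)c4c2O[C@H](c2ccc(OCc5ccccc5)c(OCc5ccccc5)c2)[C@@H](OCc5ccccc5)C4)[C@@H](O/C=C/C)[C@@H](c2ccc(OCc5ccccc5)c(OCc5ccccc5)c2)O3)c2c(OCc5ccccc5)cc(OCc5ccccc5)cc2O[C@@H]1c1ccc(OCc5ccccc5)c(OCc5ccccc5)c1 | intermediate
30 | as 28 with free 3-hydroxyls on the top and middle units | O[C@@H]1[C@@H](c2c(OCc5ccccc5)cc3c(c2OCc5ccccc5)[C@H](c2c(OCc5ccccc5)cc(OCc5ccccc5)c4c2O[C@H](c2ccc(OCc5ccccc5)c(OCc5ccccc5)c2)[C@@H](OCc5ccccc5)C4)[C@@H](O)[C@@H](c2ccc(OCc5ccccc5)c(OCc5ccccc5)c2)O3)c2c(OCc5ccccc5)cc(OCc5ccccc5)cc2O[C@@H]1c1ccc(OCc5ccccc5)c(OCc5ccccc5)c1 | intermediate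
31 | 3,4,5-tris(benzyloxy)benzoic acid | OC(=O)c1cc(OCc5ccccc5)c(OCc5ccccc5)c(OCc5ccccc5)c1 | starting material
32 | nonadeca-O-benzyl ether of the target (both gallates as tris(benzyloxy)benzoates) | O=C(O[C@@H]1[C@@H](c2c(OCc5ccccc5)cc3c(c2OCc5ccccc5)[C@H](c2c(OCc5ccccc5)cc(OCc5ccccc5)c4c2O[C@H](c2ccc(OCc5ccccc5)c(OCc5ccccc5)c2)[C@@H](OCc5ccccc5)C4)[C@@H](OC(=O)c2cc(OCc5ccccc5)c(OCc5ccccc5)c(OCc5ccccc5)c2)[C@@H](c2ccc(OCc5ccccc5)c(OCc5ccccc5)c2)O3)c2c(OCc5ccccc5)cc(OCc5ccccc5)cc2O[C@@H]1c1ccc(OCc5ccccc5)c(OCc5ccccc5)c1)c1cc(OCc5ccccc5)c(OCc5ccccc5)c(OCc5ccccc5)c1 | intermediate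
33 | CNP0112921.1 | O=C(O[C@@H]1[C@@H](c2c(O)cc3c(c2O)[C@H](c2c(O)cc(O)c4c2O[C@H](c2ccc(O)c(O)c2)[C@@H](O)C4)[C@@H](OC(=O)c2cc(O)c(O)c(O)c2)[C@@H](c2ccc(O)c(O)c2)O3)c2c(O)cc(O)cc2O[C@@H]1c1ccc(O)c(O)c1)c1cc(O)c(O)c(O)c1 | target

**Step count and risks**
Total steps: 20. Longest linear sequence: 11 steps (1, 2, 3, 6, 7, 8, 14, 17, 18, 19, 20).

Step 14 (most likely to fail). The cesium aldolate may cleave by retro-aldol reaction or enolize before the aryne captures it, the two fluoride-triggered releases may run at different rates, or the aryl anion may be protonated instead of closing the ring. The fallback makes the two bonds one after the other by known chemistry, setting out from 22 and 12 and coming back at 28. Aldehyde 22 is treated with HC(OMe)3 and pyridinium p-toluenesulfonate in methanol to give the hydroxy dimethyl acetal F1, the triethylsilyl ether being cleaved in the same acidic methanol. F1 and 12 with CsF in MeCN at rt give, by ordinary aryne O–H insertion, the aryl ether F2; the two ring positions ortho to the new ether oxygen are equivalent. Me3SiOTf in CH2Cl2 at −78 °C in the presence of 27 ionizes the acetal, the oxocarbenium ion closes onto the ring by Friedel–Crafts attack to the 4-methoxyflavan F3, and F3 ionizes again in the same flask and is captured by 27 to give 28.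

Step 6. The flavanyl cation may attack the position between the silyloxy and benzyloxy groups (poor site selectivity), or self-condensation of the cation may outrun the bromine-deactivated arene. The fallback sets out from 4 and comes back at 12. Compound 4 is coupled (Me3SiOTf, THF/CH2Cl2, −78 → 0 °C) with excess phloroglucinol, whose three positions are equivalent, to give the 4β-(2,4,6-trihydroxyphenyl) adduct F4. The unhindered para hydroxyl is carbamoylated with isopropyl isocyanate (Et3N cat., CH2Cl2, 0 °C) to the mono-carbamate F5. The two flanked hydroxyls are benzylated (BnBr, K2CO3, acetone) to F6. Carbamate-directed ortho-lithiation (Me3SiOTf/TMEDA, then n-BuLi/TMEDA, −78 °C, then Me3SiCl) gives the ortho-silyl carbamate F7. One-pot carbamate cleavage and triflation (DBU, Et2NH, MeCN, 40 °C, then PhNTf2) gives 12.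

Step 17. Capture of the hindered C4 cation may be slow, so that attack through C6 of 27, further alkylation of the electron-rich rings of the product, or acid cleavage of the existing 4→6 bond compete. The fallback sets out from 24 and comes back at 28. Compound 24 is converted with benzyl mercaptan and catalytic BF3·OEt2 (CH2Cl2, −40 °C) into the 4β-benzylthio ether F8. F8 is then activated with AgBF4 in THF at 0 °C in the presence of 27, a thiophilic activation without Brønsted acid, to give 28.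

**Further compounds**
F1 | step 14 | (1R,2S)-2-(allyloxy)-1-[3,4-bis(benzyloxy)phenyl]-3,3-dimethoxypropan-1-ol | C=CCO[C@H](C(OC)OC)[C@H](O)c1ccc(OCc5ccccc5)c(OCc5ccccc5)c1
F2 | step 14 | aryl ether of F1 with the 3,5-bis(benzyloxy)-4-(flavan-4β-yl)phenyl group (flavan as in 12) | C=CCO[C@@H]1[C@@H](c2c(OCc5ccccc5)cc(O[C@H](c3ccc(OCc5ccccc5)c(OCc5ccccc5)c3)[C@H](OCC=C)C(OC)OC)cc2OCc5ccccc5)c2c(OCc5ccccc5)cc(OCc5ccccc5)cc2O[C@@H]1c1ccc(OCc5ccccc5)c(OCc5ccccc5)c1
F3 | step 14 | 4-O-methyl ether of 24 (C4 epimers) | C=CCO[C@@H]1[C@@H](c2c(OCc5ccccc5)cc3c(c2OCc5ccccc5)C(OC)[C@@H](OCC=C)[C@@H](c2ccc(OCc5ccccc5)c(OCc5ccccc5)c2)O3)c2c(OCc5ccccc5)cc(OCc5ccccc5)cc2O[C@@H]1c1ccc(OCc5ccccc5)c(OCc5ccccc5)c1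
F4 | step 6 | 3-O-allyl-tetra-O-benzyl-epicatechin-(4β→2)-phloroglucinol | C=CCO[C@@H]1[C@@H](c2c(O)cc(O)cc2O)c2c(OCc5ccccc5)cc(OCc5ccccc5)cc2O[C@@H]1c1ccc(OCc5ccccc5)c(OCc5ccccc5)c1
F5 | step 6 | F4 with the para hydroxyl as N-isopropylcarbamate | C=CCO[C@@H]1[C@@H](c2c(O)cc(OC(=O)NC(C)C)cc2O)c2c(OCc5ccccc5)cc(OCc5ccccc5)cc2O[C@@H]1c1ccc(OCc5ccccc5)c(OCc5ccccc5)c1
F6 | step 6 | F5 with the two flanked hydroxyls benzylated | C=CCO[C@@H]1[C@@H](c2c(OCc5ccccc5)cc(OC(=O)NC(C)C)cc2OCc5ccccc5)c2c(OCc5ccccc5)cc(OCc5ccccc5)cc2O[C@@H]1c1ccc(OCc5ccccc5)c(OCc5ccccc5)c1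
F7 | step 6 | F6 with a trimethylsilyl group ortho to the carbamate | C=CCO[C@@H]1[C@@H](c2c(OCc5ccccc5)cc(OC(=O)NC(C)C)c([Si](C)(C)C)c2OCc5ccccc5)c2c(OCc5ccccc5)cc(OCc5ccccc5)cc2O[C@@H]1c1ccc(OCc5ccccc5)c(OCc5ccccc5)c1
F8 | step 17 | 4β-benzylthio analogue of 24 | C=CCO[C@@H]1[C@@H](c2c(OCc5ccccc5)cc3c(c2OCc5ccccc5)[C@H](SCc5ccccc5)[C@@H](OCC=C)[C@@H](c2ccc(OCc5ccccc5)c(OCc5ccccc5)c2)O3)c2c(OCc5ccccc5)cc(OCc5ccccc5)cc2O[C@@H]1c1ccc(OCc5ccccc5)c(OCc5ccccc5)c1
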